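**Retrosynthetic overview**
1. The target comes from its trimethyl ether by O-demethylation; rings A/D are the biaryl pair, rings B/C the diaryl ether pair.
2. The 16-membered macrocycle is the only ring formed and is formed last: intramolecular McMurry coupling of a ring C / ring D dialdehyde, then hydrogenation, gives the C–D ethano bridge.
3. The A–B ethano bridge is the key C–C bond: intermolecular Perkin (aldol-type) condensation of an A–D biaryl arylacetic acid with a B–C diaryl ether aldehyde, then decarboxylation and hydrogenation.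
4. The A–D biaryl comes from a Suzuki coupling of a ring A boronate with a ring D salicylate triflate; the B–C diaryl ether from SNAr of isovanillin on methyl 4-fluorobenzoate.
5. All four benzene rings are bought as simple arenes.

Assumption: the SMILES has no stereodescriptor and the target has no stereogenic centre (the biaryl axis is unassigned), so the compound is made exactly as drawn and no asymmetric step is needed.
Assumption: salt or metal-bound forms of a product that are only protonated on aqueous work-up (carboxylate, alkoxide, aryl borate) are not counted as separate compounds.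

**Route**

Step 1
Reactants: 1 methyl 2-(3-methoxyphenyl)acetate
Product: 2 methyl 2-(2-bromo-5-methoxyphenyl)acetate
Conditions: NBS (1.05 equiv), MeCN, 0 °C → rt, dark
Reagents that add atoms: N-bromosuccinimide, O=C1CCC(=O)N1Br
Why: Electrophilic aromatic bromination; NBS in MeCN brominates the anisole ring para to OMe (the position ortho to the CH2CO2Me arm), and the benzylic position is untouched in the dark.

Step 2
Reactants: 2 methyl 2-(2-bromo-5-methoxyphenyl)acetate
Product: 3 methyl 2-[5-methoxy-2-(4,4,5,5-tetramethyl-1,3,2-dioxaborolan-2-yl)phenyl]acetate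
Conditions: B2pin2 (1.2 equiv), PdCl2(dppf) (3 mol %), KOAc (3 equiv), 1,4-dioxane, 90 °C
Reagents that add atoms: bis(pinacolato)diboron, CC1(C)OB(OC1(C)C)B1OC(C)(C)C(C)(C)O1
Why: Miyaura borylation; the aryl bromide adds to zerovalent palladium and acetate-assisted transmetalation from B2pin2 gives the boronate, KOAc being too weak to enolise the ester or cause homocoupling.

Step 3
Reactants: 4 methyl 2-hydroxy-3-methoxybenzoate
Product: 5 methyl 3-methoxy-2-(trifluoromethylsulfonyloxy)benzoate
Conditions: Tf2O (1.2 equiv), pyridine, CH2Cl2, 0 °C → rt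
Reagents that add atoms: trifluoromethanesulfonic anhydride, O=S(=O)(OS(=O)(=O)C(F)(F)F)C(F)(F)F
Why: O-Sulfonylation (triflate formation) turns the cheap salicylate into a cross-coupling electrophile activated by its ortho ester.

Step 4
Reactants: 3 methyl 2-[5-methoxy-2-(4,4,5,5-tetramethyl-1,3,2-dioxaborolan-2-yl)phenyl]acetate; 5 methyl 3-methoxy-2-(trifluoromethylsulfonyloxy)benzoate
Product: 6 methyl 3-methoxy-2-[4-methoxy-2-(2-methoxy-2-oxoethyl)phenyl]benzoate (A–D biaryl diester)
Conditions: Pd(OAc)2 (5 mol %), SPhos (10 mol %), K3PO4 (3 equiv), toluene/H2O 10:1, 90 °C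
Reagents that add atoms: none
Why: Suzuki–Miyaura cross-coupling; the electron-poor triflate adds readily to zerovalent palladium and the bulky, electron-rich SPhos ligand carries transmetalation and reductive elimination through to the tri-ortho-substituted biaryl.

Step 5
Reactants: 6 methyl 3-methoxy-2-[4-methoxy-2-(2-methoxy-2-oxoethyl)phenyl]benzoate
Product: 7 2-{5-methoxy-2-[2-methoxy-6-(methoxycarbonyl)phenyl]phenyl}acetic acid
Conditions: LiOH·H2O (1.2 equiv), THF/H2O 3:1, 0 °C → rt; then 1 M HCl
Reagents that add atoms: lithium hydroxide, [Li+].[OH-]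
Why: Chemoselective saponification; the unhindered aliphatic arylacetate ester hydrolyses far faster than the benzoate flanked by the ortho aryl group, so only the acetic acid arm is freed.

Step 6
Reactants: 8 isovanillin (3-hydroxy-4-methoxybenzaldehyde); 9 methyl 4-fluorobenzoate
Product: 10 methyl 4-(5-formyl-2-methoxyphenoxy)benzoate (B–C diaryl ether)
Conditions: K2CO3 (2 equiv), DMSO, 120 °C
Reagents that add atoms: none
Why: Nucleophilic aromatic substitution (SNAr); the deprotonated phenol of 8 attacks the fluoroarene para to its ester and fluoride leaves, while the non-enolisable aldehyde is inert to carbonate.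

Step 7 (key step)
Reactants: 7 2-{5-methoxy-2-[2-methoxy-6-(methoxycarbonyl)phenyl]phenyl}acetic acid; 10 methyl 4-(5-formyl-2-methoxyphenoxy)benzoate
Product: 13 (2E)-3-{4-methoxy-3-[4-(methoxycarbonyl)phenoxy]phenyl}-2-{5-methoxy-2-[2-methoxy-6-(methoxycarbonyl)phenyl]phenyl}prop-2-enoic acid, via mixed anhydride 11 (not isolated), via β-acetoxy acid 12 (not isolated)
Conditions: Ac2O (5 equiv), Et3N (3 equiv), 110 °C; then H2O, HCl
Reagents that add atoms: none
Why: Perkin condensation (Oglialoro form), an intermolecular aldol condensation: Et3N enolises 11, the enolate adds to the non-enolisable aldehyde 10, acetyl transfer gives 12, and E1cB loss of acetate forms the C=C bond as the preferred (E)-acid with the two aryl groups cis (geometry is erased in step 9).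

Step 8
Reactants: 13 the (2E)-diarylpropenoic acid
Product: 14 methyl 3-methoxy-2-{4-methoxy-2-[(Z)-2-{4-methoxy-3-[4-(methoxycarbonyl)phenoxy]phenyl}ethenyl]phenyl}benzoate
Conditions: Cu powder (0.5 equiv), quinoline, 205 °C, N2
Reagents that add atoms: none
Why: Copper-mediated protodecarboxylation of the α-arylcinnamic acid, the classical second stage of the Perkin stilbene synthesis, replaces CO2H by H to give mainly the (Z)-stilbene (any (E) isomer is equally usable).

Step 9
Reactants: 14 the (Z)-stilbene diester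
Product: 15 methyl 3-methoxy-2-{4-methoxy-2-[2-{4-methoxy-3-[4-(methoxycarbonyl)phenoxy]phenyl}ethyl]phenyl}benzoate
Conditions: H2 (1 atm), 10% Pd/C, EtOAc, rt
Reagents that add atoms: none
Why: Heterogeneous catalytic hydrogenation saturates the stilbene C=C to the flexible bibenzyl while aryl esters, methyl ethers and the diaryl ether are inert.

Step 10
Reactants: 15 the bibenzyl diester
Product: 16 {2-[2-(2-{3-[4-(hydroxymethyl)phenoxy]-4-methoxyphenyl}ethyl)-4-methoxyphenyl]-3-methoxyphenyl}methanol (diol)
Conditions: LiAlH4 (2.5 equiv), THF, 0 °C → rt; then H2O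
Reagents that add atoms: none
Why: Hydride reduction converts both methyl esters into benzylic alcohols, and nothing else in the molecule is reducible by LiAlH4.

Step 11
Reactants: 16 the diol
Product: 17 2-[2-(2-{3-(4-formylphenoxy)-4-methoxyphenyl}ethyl)-4-methoxyphenyl]-3-methoxybenzaldehyde (dialdehyde)
Conditions: activated MnO2 (20 equiv), CH2Cl2, rt
Reagents that add atoms: none
Why: Benzylic alcohol oxidation on MnO2 stops cleanly at the aldehyde and delivers the dialdehyde for ring closure.

Step 12
Reactants: 17 the dialdehyde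
Product: 19 trimethyl ether of the target bearing a (Z)-CH=CH bridge between rings C and D (16-membered cyclic stilbene), via titanium pinacolate 18 (not isolated)
Conditions: TiCl4 (12 equiv), Zn dust (24 equiv), pyridine, THF, reflux; 17 added over 20 h (final 2 mM)
Reagents that add atoms: none
Why: Intramolecular McMurry coupling; zerovalent titanium made from TiCl4 and Zn couples the two aldehydes reductively to 18 and deoxygenates it to the alkene, high dilution favouring the 16-membered ring over oligomers (alkene geometry is irrelevant, it is hydrogenated next).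

Step 13
Reactants: 19 the cyclic stilbene
Product: 20 tri-O-methyl ether of the target
Conditions: H2 (1 atm), 10% Pd/C, EtOAc/THF, rt
Reagents that add atoms: none
Why: Catalytic hydrogenation of the strained cyclic stilbene C=C gives the saturated C–D bridge, and no other group is affected.

Step 14
Reactants: 20 tri-O-methyl ether of the target
Product: 21 target
Conditions: BBr3 (9 equiv), CH2Cl2, −78 °C → rt; then H2O
Reagents that add atoms: none
Why: Lewis acid O-demethylation; BBr3 complexes each aryl methyl ether and bromide cleaves the O–CH3 bond by SN2, leaving the diaryl ether and both bridges intact, and hydrolysis frees the three phenols of the target, which has no stereocentre to set.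

**Compound list**
1 | methyl 2-(3-methoxyphenyl)acetate | COC(=O)Cc1cccc(OC)c1 | starting material
2 | methyl 2-(2-bromo-5-methoxyphenyl)acetate | COC(=O)Cc1cc(OC)ccc1Br | intermediate
3 | methyl 2-[5-methoxy-2-(4,4,5,5-tetramethyl-1,3,2-dioxaborolan-2-yl)phenyl]acetate | COC(=O)Cc1cc(OC)ccc1B1OC(C)(C)C(C)(C)O1 | intermediate
4 | methyl 2-hydroxy-3-methoxybenzoate | COC(=O)c1cccc(OC)c1O | starting material
5 | methyl 3-methoxy-2-(trifluoromethylsulfonyloxy)benzoate | COC(=O)c1cccc(OC)c1OS(=O)(=O)C(F)(F)F | intermediate
6 | methyl 3-methoxy-2-[4-methoxy-2-(2-methoxy-2-oxoethyl)phenyl]benzoate | COC(=O)Cc1cc(OC)ccc1-c1c(OC)cccc1C(=O)OC | intermediate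
7 | 2-{5-methoxy-2-[2-methoxy-6-(methoxycarbonyl)phenyl]phenyl}acetic acid | OC(=O)Cc1cc(OC)ccc1-c1c(OC)cccc1C(=O)OC | intermediate
8 | isovanillin (3-hydroxy-4-methoxybenzaldehyde) | COc1ccc(C=O)cc1O | starting material
9 | methyl 4-fluorobenzoate | COC(=O)c1ccc(F)cc1 | starting material
10 | methyl 4-(5-formyl-2-methoxyphenoxy)benzoate | COC(=O)c1ccc(Oc2cc(C=O)ccc2OC)cc1 | intermediate
11 | mixed acetic anhydride of acid 7 (not isolated) | CC(=O)OC(=O)Cc1cc(OC)ccc1-c1c(OC)cccc1C(=O)OC | intermediate
12 | 3-acetoxy-3-{4-methoxy-3-[4-(methoxycarbonyl)phenoxy]phenyl}-2-{5-methoxy-2-[2-methoxy-6-(methoxycarbonyl)phenyl]phenyl}propanoic acid, racemic diastereomer mixture (not isolated) | OC(=O)C(c1cc(OC)ccc1-c1c(OC)cccc1C(=O)OC)C(OC(C)=O)c1ccc(OC)c(Oc2ccc(cc2)C(=O)OC)c1 | intermediate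
13 | (2E)-3-{4-methoxy-3-[4-(methoxycarbonyl)phenoxy]phenyl}-2-{5-methoxy-2-[2-methoxy-6-(methoxycarbonyl)phenyl]phenyl}prop-2-enoic acid | OC(=O)/C(=C/c1ccc(OC)c(Oc2ccc(cc2)C(=O)OC)c1)c1cc(OC)ccc1-c1c(OC)cccc1C(=O)OC | intermediate
14 | methyl 3-methoxy-2-{4-methoxy-2-[(Z)-2-{4-methoxy-3-[4-(methoxycarbonyl)phenoxy]phenyl}ethenyl]phenyl}benzoate | COC(=O)c1ccc(Oc2cc(/C=C\c3cc(OC)ccc3-c3c(OC)cccc3C(=O)OC)ccc2OC)cc1 | intermediate
15 | methyl 3-methoxy-2-{4-methoxy-2-[2-{4-methoxy-3-[4-(methoxycarbonyl)phenoxy]phenyl}ethyl]phenyl}benzoate | COC(=O)c1ccc(Oc2cc(CCc3cc(OC)ccc3-c3c(OC)cccc3C(=O)OC)ccc2OC)cc1 | intermediate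
16 | {2-[2-(2-{3-[4-(hydroxymethyl)phenoxy]-4-methoxyphenyl}ethyl)-4-methoxyphenyl]-3-methoxyphenyl}methanol | OCc1ccc(Oc2cc(CCc3cc(OC)ccc3-c3c(OC)cccc3CO)ccc2OC)cc1 | intermediate
17 | 2-[2-(2-{3-(4-formylphenoxy)-4-methoxyphenyl}ethyl)-4-methoxyphenyl]-3-methoxybenzaldehyde | O=Cc1ccc(Oc2cc(CCc3cc(OC)ccc3-c3c(OC)cccc3C=O)ccc2OC)cc1 | intermediate
18 | titanium-bound cyclic 1,2-diolate (pinacolate) of the macrocycle, drawn as the free diol, diastereomer mixture (not isolated) | COc1ccc2c(c1)CCc1ccc(OC)c(c1)Oc1ccc(cc1)C(O)C(O)c1cccc(OC)c1-2 | intermediate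
19 | trimethyl ether of the target with a (Z)-CH=CH bridge between rings C and D | COc1ccc2c(c1)CCc1ccc(OC)c(c1)Oc1ccc(cc1)/C=C\c1cccc(OC)c1-2 | intermediate
20 | tri-O-methyl ether of the target | COc1ccc2c(c1)CCc1ccc(OC)c(c1)Oc1ccc(cc1)CCc1cccc(OC)c1-2 | intermediate
21 | target | Oc1ccc2c(c1)CCc1ccc(O)c(c1)Oc1ccc(cc1)CCc1cccc(O)c1-2 | target

**Summary**
Total steps: 14. Longest linear sequence: 12 steps (steps 1, 2, 4, 5, 7, 8, 9, 10, 11, 12, 13, 14, from compound 1). Steps 3 and 6 are side branches.

**Three steps most likely to fail, with fallbacks**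

Step 12 (McMurry macrocyclisation; strained 16-membered ring, risk of oligomers and pinacols). The fallback closes the ring through sulfur and then contracts it. It sets out from diol 16: PBr3 in CH2Cl2 at 0 °C gives the bis(bromomethyl) compound F1. Slow simultaneous addition of F1 and Na2S·9H2O to EtOH/toluene at high dilution gives the 17-membered cyclic thioether F2 by twofold SN2. mCPBA (2.2 equiv, CH2Cl2, 0 °C) oxidises it to the cyclic sulfone F3. A Ramberg–Bäcklund ring contraction (CBr2F2, KOH on Al2O3, t-BuOH/CH2Cl2) extrudes SO2 and gives the cyclic stilbene 19, where the route is rejoined before step 13.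

Step 8 (Cu/quinoline decarboxylation at 205 °C; risk of charring or ester loss). The fallback removes the carboxyl group by a radical path after saturating the alkene. It sets out from acid 13: hydrogenation (H2 3 atm, Pd/C, EtOAc/AcOH) gives the racemic 2,3-diarylpropanoic acid F4. N-Hydroxypyridine-2-thione, DCC and catalytic DMAP (CH2Cl2, dark) convert it into the Barton ester F5. Irradiation with a tungsten lamp in toluene with t-BuSH gives Barton reductive decarboxylation directly to bibenzyl 15, where the route is rejoined before step 10 (step 9 is then not needed).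

Step 4 (Suzuki coupling to a tri-ortho-substituted biaryl; risk of triflate hydrolysis and protodeboronation). The fallback reverses the polarity in a base-free Negishi coupling. It sets out from bromide 2 (step 2 is skipped). Purchased methyl 2-iodo-3-methoxybenzoate (COC(=O)c1cccc(OC)c1I) is treated with zinc dust and LiCl in THF to give [2-methoxy-6-(methoxycarbonyl)phenyl]zinc iodide F6. Coupling of F6 with 2 (Pd(OAc)2, SPhos, THF, 60 °C) gives the biaryl diester 6, where the route is rejoined before step 5.

**Further compounds**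
F1 | step 12 | 2-[2-(2-{3-[4-(bromomethyl)phenoxy]-4-methoxyphenyl}ethyl)-4-methoxyphenyl]-1-(bromomethyl)-3-methoxybenzene | BrCc1ccc(Oc2cc(CCc3cc(OC)ccc3-c3c(OC)cccc3CBr)ccc2OC)cc1
F2 | step 12 | 17-membered cyclic thioether (CH2–S–CH2 between rings C and D) of the trimethyl ether skeleton | COc1ccc2c(c1)CCc1ccc(OC)c(c1)Oc1ccc(cc1)CSCc1cccc(OC)c1-2
F3 | step 12 | corresponding cyclic sulfone (CH2–SO2–CH2 between rings C and D) | COc1ccc2c(c1)CCc1ccc(OC)c(c1)Oc1ccc(cc1)CS(=O)(=O)Cc1cccc(OC)c1-2
F4 | step 8 | 3-{4-methoxy-3-[4-(methoxycarbonyl)phenoxy]phenyl}-2-{5-methoxy-2-[2-methoxy-6-(methoxycarbonyl)phenyl]phenyl}propanoic acid (racemic) | OC(=O)C(Cc1ccc(OC)c(Oc2ccc(cc2)C(=O)OC)c1)c1cc(OC)ccc1-c1c(OC)cccc1C(=O)OC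
F5 | step 8 | 2-thioxopyridin-1(2H)-yl ester (Barton ester) of acid F4 | S=C1C=CC=CN1OC(=O)C(Cc1ccc(OC)c(Oc2ccc(cc2)C(=O)OC)c1)c1cc(OC)ccc1-c1c(OC)cccc1C(=O)OC
F6 | step 4 | [2-methoxy-6-(methoxycarbonyl)phenyl]zinc iodide | COC(=O)c1cccc(OC)c1[Zn]I
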